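## Retrosynthetic overview
1. Target 30 ⇒ final desilylation and a Steglich ester bond: hydroxy-lactone 22 + bis-silylated dienoic acid 28.
2. 22 ⇒ furyl carbinol 19. The only ring-forming event is the oxidative ring expansion of the furan to the six-membered pyranone (Achmatowicz). Lactol oxidation and Luche reduction then set C4.
3. 19 ⇒ boronic ester 8. C8, C9 and C10 are inserted one after the other by three stereospecific 1,2-metallate shifts. The last uses the carbamate of (R)-but-3-en-2-ol and gives the tertiary vinyl carbinol after C–B oxidation.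
4. 8 ⇒ furan + methacrolein: catalytic asymmetric furylzinc addition sets C5, and syn-selective Rh hydroboration sets C6.
5. 28 ⇒ 2,3-dihydrofuran + CH2O: new organocatalytic hydroxymethylation of the free lactol sets C6′, followed by Wittig and Doebner reactions.

Assumption: the chiral ligands, ethyl 2,4,6-triisopropylbenzoate, Ph3P=C(CH3)CHO and enantiopure (R)-but-3-en-2-ol are bought. Locants C1–C12 run from the lactone carbonyl along the chain to the vinyl CH2, so ring positions 5 and 6 are C4 and C5. Primed locants belong to the dienoate.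

## Route

Step 1
Reactants: 1 furan; 2 methacrolein
Product: 6 (R)-tert-butyl{[1-(furan-2-yl)-2-methylprop-2-en-1-yl]oxy}dimethylsilane, via 2-furyllithium 3 (not isolated), via ethyl(furan-2-yl)zinc 4 (not isolated), via ethylzinc alkoxide 5 (not isolated)
Conditions: 1, n-BuLi, t-BuOMe, 0 °C; EtZnCl, −78 to 0 °C; TEEDA, (−)-MIB (10 mol %), toluene, then 2, −10 °C; TBSOTf, 0 °C, same flask
Reagents that add atoms: tert-butyldimethylsilyl trifluoromethanesulfonate, CC(C)(C)[Si](C)(C)OS(=O)(=O)C(F)(F)F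
Why: Ligand-accelerated catalytic asymmetric 1,2-addition of a heteroarylzinc to an enal, in which (−)-MIB directs the furyl group to the Si face of 2 and sets (5R); TEEDA masks LiCl to suppress the racemic background, the zinc alkoxide is silylated in situ, and the minor enantiomer is removed later as a diastereomer.

Step 2
Reactants: 6 (R)-tert-butyl{[1-(furan-2-yl)-2-methylprop-2-en-1-yl]oxy}dimethylsilane
Product: 8 tert-butyl{[(1R,2S)-1-(furan-2-yl)-2-methyl-3-(4,4,5,5-tetramethyl-1,3,2-dioxaborolan-2-yl)propyl]oxy}dimethylsilane, via catechol boronic ester 7 (not isolated)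
Conditions: RhCl(PPh3)3 (3 mol %), catecholborane, THF, −20 °C to rt; then pinacol, rt
Reagents that add atoms: catecholborane, B1Oc2ccccc2O1; pinacol, CC(C)(O)C(C)(C)O
Why: Rh-catalysed hydroboration of a 1,1-disubstituted allylic silyl ether puts boron on the terminal carbon and is syn-selective (the reverse of 9-BBN), because the alkene binds rhodium in the conformer that holds the C–OSi bond anti to the metal, which sets (6S).

Step 3
Reactants: 8 tert-butyl{[(1R,2S)-1-(furan-2-yl)-2-methyl-3-(4,4,5,5-tetramethyl-1,3,2-dioxaborolan-2-yl)propyl]oxy}dimethylsilane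
Product: 12 tert-butyl{[(1R,2S,4S)-1-(furan-2-yl)-2,4-dimethyl-5-(4,4,5,5-tetramethyl-1,3,2-dioxaborolan-2-yl)pentyl]oxy}dimethylsilane, via aroyloxyethyl boronate complex 9 (not isolated), via secondary boronic ester 10 (not isolated), via chloromethyl boronate complex 11 (not isolated)
Conditions: ethyl 2,4,6-triisopropylbenzoate, (−)-sparteine, s-BuLi, Et2O, −78 °C, 5 h; 8, −78 °C, then 35 °C; same flask: BrCH2Cl, n-BuLi, −78 °C to rt
Reagents that add atoms: ethyl 2,4,6-triisopropylbenzoate, CCOC(=O)c1c(C(C)C)cc(C(C)C)cc1C(C)C; bromochloromethane, ClCBr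
Why: Lithiation–borylation followed by Matteson homologation, in which the sparteine-derived (S)-α-lithioethyl benzoate is borylated with retention and C7 migrates antiperiplanar to the carboxylate (invertive 1,2-metallate shift) to set the C8 centre [(8R) in the target] under reagent control; the chloromethyl boronate then inserts C9 with retention at the migrating C8.

Step 4
Reactants: 13 (R)-but-3-en-2-ol
Product: 14 (R)-but-3-en-2-yl N,N-diisopropylcarbamate
Conditions: NaH, THF, 0 °C; iPr2NCOCl, reflux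
Reagents that add atoms: N,N-diisopropylcarbamoyl chloride, CC(C)N(C(C)C)C(=O)Cl
Why: O-Carbamoylation of the alkoxide does not touch the stereocentre and installs the group that directs lithiation and later leaves.

Step 5
Reactants: 14 (R)-but-3-en-2-yl N,N-diisopropylcarbamate; 12 tert-butyl{[(1R,2S,4S)-1-(furan-2-yl)-2,4-dimethyl-5-(4,4,5,5-tetramethyl-1,3,2-dioxaborolan-2-yl)pentyl]oxy}dimethylsilane
Product: 18 (3S,5R,7S,8R)-8-[(tert-butyldimethylsilyl)oxy]-8-(furan-2-yl)-3,5,7-trimethyloct-1-en-3-ol, via lithiated carbamate 15 (not isolated), via allylic boronate complex 16 (not isolated), via tertiary allylic boronic ester 17 (not isolated)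
Conditions: 14 (1.3 equiv), s-BuLi, TMEDA, Et2O, −78 °C; 12, −78 °C to rt; then THF, 2 M NaOH, 30 % H2O2, 0 °C to rt
Reagents that add atoms: hydrogen peroxide, OO
Why: Lithiation–borylation of a secondary allylic carbamate, with retentive deprotonation, α-selective retentive borylation, invertive 1,2-metallate shift of C9 and retentive C–B oxidation; in net terms the carbinol H of 14 is replaced by C9 with retention, which forms C9–C10 and sets (10S).

Step 6
Reactants: 18 (3S,5R,7S,8R)-8-[(tert-butyldimethylsilyl)oxy]-8-(furan-2-yl)-3,5,7-trimethyloct-1-en-3-ol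
Product: 20 (2R)-6-hydroxy-2-[(2S,4R,6S)-6-hydroxy-4,6-dimethyloct-7-en-2-yl]-2H-pyran-3(6H)-one, via furyl diol 19 (not isolated)
Conditions: TBAF, THF, 0 °C to rt; then H2O, NaHCO3, NaOAc, NBS (1.05 equiv), 0 °C, same flask
Reagents that add atoms: water, O
Why: Achmatowicz oxidative ring expansion, in which NBS attacks the electron-rich furan far faster than the monosubstituted vinyl group, the 2,5-dioxygenated dihydrofuran opens to the cis-enedione, and the freed C5 hydroxyl closes on the aldehyde to give the six-membered lactol with C5 untouched.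

Step 7
Reactants: 20 (2R)-6-hydroxy-2-[(2S,4R,6S)-6-hydroxy-4,6-dimethyloct-7-en-2-yl]-2H-pyran-3(6H)-one
Product: 22 (5R,6R)-5-hydroxy-6-[(2S,4R,6S)-6-hydroxy-4,6-dimethyloct-7-en-2-yl]-5,6-dihydro-2H-pyran-2-one, via pyran-3,6-dione 21 (not isolated)
Conditions: DMP, CH2Cl2, 0 °C; then MeOH, CeCl3·7H2O, NaBH4, −78 °C, same flask
Reagents that add atoms: none
Why: Lactol-to-lactone oxidation followed by Luche 1,2-reduction, in which the almost flat ene-dione ring takes hydride on the face anti to the side chain and so sets (4R) cis to it; the one-flask sequence avoids handling the enolisable dione, and the tertiary carbinol is inert to both reagents.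

Step 8
Reactants: 23 2,3-dihydrofuran
Product: 26 (2E,4S)-6-hydroxy-4-(hydroxymethyl)-2-methylhex-2-enal, via oxolan-2-ol 24 (not isolated), via hydroxymethyl lactol 25 (not isolated)
Conditions: H2O, HCl (0.5 mol %), 0 °C to rt; pH 7 phosphate buffer/THF, (S)-α,α-diphenylprolinol TMS ether (20 mol %), 37 % aq. CH2O (1.1 equiv), rt; Ph3P=C(CH3)CHO (2.2 equiv), 60 °C, same flask
Reagents that add atoms: water, O; formaldehyde, C=O; 2-(triphenyl-λ5-phosphanylidene)propanal, CC(C=O)=P(c1ccccc1)(c1ccccc1)c1ccccc1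
Why: Proposed new method: enamine-catalysed asymmetric α-hydroxymethylation run directly on an unprotected γ-lactol; 24 holds about a tenth of open 4-hydroxybutanal, which condenses with the (S)-catalyst to the E-enamine whose one face is blocked by the CPh2(OTMS) group, so CH2O adds to the free face and sets the (R) centre of 25 [(S) at C6′ in 26]; re-closure to lactol 25 withdraws the α-branched β-hydroxy aldehyde from retro-aldol, dehydration and racemisation until the stabilised ylide traps the open form E-selectively; the closest known reaction type is the diarylprolinol silyl ether catalysed α-hydroxymethylation of simple or O-protected aliphatic aldehydes with in situ Wittig olefination.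

Step 9
Reactants: 26 (2E,4S)-6-hydroxy-4-(hydroxymethyl)-2-methylhex-2-enal
Product: 28 (2E,4E,6S)-8-[(tert-butyldimethylsilyl)oxy]-6-{[(tert-butyldimethylsilyl)oxy]methyl}-4-methylocta-2,4-dienoic acid, via bis-silyl enal 27 (not isolated)
Conditions: TBSCl (2.3 equiv), DMAP (5 mol %), pyridine, 0 °C to rt; then malonic acid, 85 °C, same flask
Reagents that add atoms: tert-butyldimethylsilyl chloride, CC(C)(C)[Si](C)(C)Cl; malonic acid, OC(=O)CC(=O)O
Why: Silylation followed by Doebner–Knoevenagel condensation and decarboxylation in the same solvent gives the (2E) acid directly, and leaving out any secondary amine avoids dienamine formation that could racemise the γ stereocentre.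

Step 10
Reactants: 22 (5R,6R)-5-hydroxy-6-[(2S,4R,6S)-6-hydroxy-4,6-dimethyloct-7-en-2-yl]-5,6-dihydro-2H-pyran-2-one; 28 (2E,4E,6S)-8-[(tert-butyldimethylsilyl)oxy]-6-{[(tert-butyldimethylsilyl)oxy]methyl}-4-methylocta-2,4-dienoic acid
Product: 29 (2R,3R)-2-[(2S,4R,6S)-6-hydroxy-4,6-dimethyloct-7-en-2-yl]-6-oxo-3,6-dihydro-2H-pyran-3-yl (2E,4E,6S)-8-[(tert-butyldimethylsilyl)oxy]-6-{[(tert-butyldimethylsilyl)oxy]methyl}-4-methylocta-2,4-dienoate
Conditions: DCC, DMAP (20 mol %), CH2Cl2, 0 °C to rt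
Reagents that add atoms: none
Why: Steglich esterification acylates the secondary allylic hydroxyl with retention at C4, while the tertiary carbinol is too hindered to react.

Step 11
Reactants: 29 (2R,3R)-2-[(2S,4R,6S)-6-hydroxy-4,6-dimethyloct-7-en-2-yl]-6-oxo-3,6-dihydro-2H-pyran-3-yl (2E,4E,6S)-8-[(tert-butyldimethylsilyl)oxy]-6-{[(tert-butyldimethylsilyl)oxy]methyl}-4-methylocta-2,4-dienoate
Product: 30 (2R,3R)-2-[(2S,4R,6S)-6-hydroxy-4,6-dimethyloct-7-en-2-yl]-6-oxo-3,6-dihydro-2H-pyran-3-yl (2E,4E,6S)-8-hydroxy-6-(hydroxymethyl)-4-methylocta-2,4-dienoate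
Conditions: HF·pyridine, pyridine, THF, 0 °C to rt
Reagents that add atoms: none
Why: Buffered fluoride desilylation frees both primary alcohols without touching the ester, the unsaturated lactone or the tertiary allylic alcohol.

## Compound list
1 | furan | c1ccoc1 | starting material
2 | methacrolein | C=C(C)C=O | starting material
3 | 2-furyllithium | [Li]c1ccco1 | intermediate
4 | ethyl(furan-2-yl)zinc | CC[Zn]c1ccco1 | intermediate
5 | ethylzinc (R)-1-(furan-2-yl)-2-methylprop-2-en-1-olate | C=C(C)[C@@H](O[Zn]CC)c1ccco1 | intermediate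
6 | (R)-tert-butyl{[1-(furan-2-yl)-2-methylprop-2-en-1-yl]oxy}dimethylsilane | C=C(C)[C@@H](O[Si](C)(C)C(C)(C)C)c1ccco1 | intermediate
7 | 2-[(2S,3R)-3-[(tert-butyldimethylsilyl)oxy]-3-(furan-2-yl)-2-methylpropyl]-1,3,2-benzodioxaborole | O1c2ccccc2OB1C[C@H](C)[C@@H](O[Si](C)(C)C(C)(C)C)c1ccco1 | intermediate
8 | tert-butyl{[(1R,2S)-1-(furan-2-yl)-2-methyl-3-(4,4,5,5-tetramethyl-1,3,2-dioxaborolan-2-yl)propyl]oxy}dimethylsilane | CC1(C)OB(C[C@H](C)[C@@H](O[Si](C)(C)C(C)(C)C)c2ccco2)OC1(C)C | intermediate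
9 | lithium boronate complex of 8 carrying the 1-(2,4,6-triisopropylbenzoyloxy)ethyl group | [Li+].CC1(C)O[B-](C[C@H](C)[C@@H](O[Si](C)(C)C(C)(C)C)c2ccco2)([C@@H](C)OC(=O)c2c(C(C)C)cc(C(C)C)cc2C(C)C)OC1(C)C | intermediate
10 | tert-butyl{[(1R,2S,4R)-1-(furan-2-yl)-2-methyl-4-(4,4,5,5-tetramethyl-1,3,2-dioxaborolan-2-yl)pentyl]oxy}dimethylsilane | CC1(C)OB([C@H](C)C[C@H](C)[C@@H](O[Si](C)(C)C(C)(C)C)c2ccco2)OC1(C)C | intermediate
11 | lithium chloromethyl boronate complex of 10 | [Li+].CC1(C)O[B-](CCl)([C@H](C)C[C@H](C)[C@@H](O[Si](C)(C)C(C)(C)C)c2ccco2)OC1(C)C | intermediate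
12 | tert-butyl{[(1R,2S,4S)-1-(furan-2-yl)-2,4-dimethyl-5-(4,4,5,5-tetramethyl-1,3,2-dioxaborolan-2-yl)pentyl]oxy}dimethylsilane | CC1(C)OB(C[C@H](C)C[C@H](C)[C@@H](O[Si](C)(C)C(C)(C)C)c2ccco2)OC1(C)C | intermediate
13 | (R)-but-3-en-2-ol | C=C[C@@H](C)O | starting material
14 | (R)-but-3-en-2-yl N,N-diisopropylcarbamate | C=C[C@@H](C)OC(=O)N(C(C)C)C(C)C | intermediate
15 | 2-lithiobut-3-en-2-yl N,N-diisopropylcarbamate (Li in the place of H, configuration retained) | C=C[C@@]([Li])(C)OC(=O)N(C(C)C)C(C)C | intermediate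
16 | lithium boronate complex of 12 carrying the 2-(carbamoyloxy)but-3-en-2-yl group | [Li+].C=C[C@@](C)(OC(=O)N(C(C)C)C(C)C)[B-]1(C[C@H](C)C[C@H](C)[C@@H](O[Si](C)(C)C(C)(C)C)c2ccco2)OC(C)(C)C(C)(C)O1 | intermediate
17 | tert-butyl{[(1R,2S,4R,6R)-1-(furan-2-yl)-2,4,6-trimethyl-6-(4,4,5,5-tetramethyl-1,3,2-dioxaborolan-2-yl)oct-7-en-1-yl]oxy}dimethylsilane | C=C[C@@](C)(B1OC(C)(C)C(C)(C)O1)C[C@H](C)C[C@H](C)[C@@H](O[Si](C)(C)C(C)(C)C)c1ccco1 | intermediate
18 | (3S,5R,7S,8R)-8-[(tert-butyldimethylsilyl)oxy]-8-(furan-2-yl)-3,5,7-trimethyloct-1-en-3-ol | C=C[C@@](C)(O)C[C@H](C)C[C@H](C)[C@@H](O[Si](C)(C)C(C)(C)C)c1ccco1 | intermediate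
19 | (1R,2S,4R,6S)-1-(furan-2-yl)-2,4,6-trimethyloct-7-ene-1,6-diol | C=C[C@@](C)(O)C[C@H](C)C[C@H](C)[C@@H](O)c1ccco1 | intermediate
20 | (2R)-6-hydroxy-2-[(2S,4R,6S)-6-hydroxy-4,6-dimethyloct-7-en-2-yl]-2H-pyran-3(6H)-one (anomer mixture) | C=C[C@@](C)(O)C[C@H](C)C[C@H](C)[C@H]1OC(O)C=CC1=O | intermediate
21 | (2R)-2-[(2S,4R,6S)-6-hydroxy-4,6-dimethyloct-7-en-2-yl]-2H-pyran-3,6-dione | C=C[C@@](C)(O)C[C@H](C)C[C@H](C)[C@H]1OC(=O)C=CC1=O | intermediate
22 | (5R,6R)-5-hydroxy-6-[(2S,4R,6S)-6-hydroxy-4,6-dimethyloct-7-en-2-yl]-5,6-dihydro-2H-pyran-2-one | C=C[C@@](C)(O)C[C@H](C)C[C@H](C)[C@H]1OC(=O)C=C[C@H]1O | intermediate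
23 | 2,3-dihydrofuran | C1=COCC1 | starting material
24 | oxolan-2-ol (lactol of 4-hydroxybutanal) | OC1CCCO1 | intermediate
25 | (3R)-3-(hydroxymethyl)oxolan-2-ol (anomer mixture) | OC1OCC[C@@H]1CO | intermediate
26 | (2E,4S)-6-hydroxy-4-(hydroxymethyl)-2-methylhex-2-enal | O=C/C(C)=C/[C@@H](CO)CCO | intermediate
27 | (2E,4S)-6-[(tert-butyldimethylsilyl)oxy]-4-{[(tert-butyldimethylsilyl)oxy]methyl}-2-methylhex-2-enal | O=C/C(C)=C/[C@@H](CO[Si](C)(C)C(C)(C)C)CCO[Si](C)(C)C(C)(C)C | intermediate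
28 | (2E,4E,6S)-8-[(tert-butyldimethylsilyl)oxy]-6-{[(tert-butyldimethylsilyl)oxy]methyl}-4-methylocta-2,4-dienoic acid | OC(=O)/C=C/C(C)=C/[C@@H](CO[Si](C)(C)C(C)(C)C)CCO[Si](C)(C)C(C)(C)C | intermediate
29 | bis-TBS ether of the target (ester of 22 and 28) | C=C[C@@](C)(O)C[C@H](C)C[C@H](C)[C@H]1OC(=O)C=C[C@H]1OC(=O)/C=C/C(C)=C/[C@@H](CO[Si](C)(C)C(C)(C)C)CCO[Si](C)(C)C(C)(C)C | intermediate
30 | (2R,3R)-2-[(2S,4R,6S)-6-hydroxy-4,6-dimethyloct-7-en-2-yl]-6-oxo-3,6-dihydro-2H-pyran-3-yl (2E,4E,6S)-8-hydroxy-6-(hydroxymethyl)-4-methylocta-2,4-dienoate | C=C[C@@](C)(O)C[C@H](C)C[C@H](C)[C@H]1OC(=O)C=C[C@H]1OC(=O)/C=C/C(C)=C/[C@@H](CO)CCO | target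

## Count and risks
Total step count: 11.
Longest linear sequence: 8 steps (1 → 2 → 3 → 5 → 6 → 7 → 10 → 11).

**Step 8 (the new step).**
- Risks: the low share of open aldehyde and N,O-acetal resting states may starve the enamine cycle. The ylide must olefinate a lactol, and the product is very polar.
- Fallback (known chemistry only): it sets out from 2 and comes back at 26. Rh(acac)(C2H4)2/(S)-BINAP-catalysed 1,4-addition of CH2=CHBF3K to purchased furan-2(5H)-one gives (S)-4-vinyldihydrofuran-2(3H)-one F1. LiAlH4 reduces it to (S)-2-vinylbutane-1,4-diol F2. Cross-metathesis of that diol with an excess of 2 (second-generation Hoveyda–Grubbs catalyst, CH2Cl2, 40 °C) gives 26.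

**Step 5.**
- Risks: the unsubstituted 1-methylallyl lithium species may be borylated at its free γ terminus or lose configuration, and migration to a fully substituted carbon may be slow.
- Fallback: it sets out from 12 and comes back at 18, and builds the carbinol by asymmetric epoxidation instead of a boron shift.
  - NaBO3·4H2O gives (2R,4S,5R)-5-[(tert-butyldimethylsilyl)oxy]-5-(furan-2-yl)-2,4-dimethylpentan-1-ol F3.
  - I2/PPh3/imidazole gives tert-butyl{[(1R,2S,4R)-1-(furan-2-yl)-5-iodo-2,4-dimethylpentyl]oxy}dimethylsilane F4.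
  - t-BuLi, then B-methoxy-9-BBN, then Pd(dppf)Cl2/AsPh3/Cs2CO3 with (E)-3-iodobut-2-en-1-ol gives (2E,5R,7S,8R)-8-[(tert-butyldimethylsilyl)oxy]-8-(furan-2-yl)-3,5,7-trimethyloct-2-en-1-ol F5.
  - Sharpless epoxidation (Ti(OiPr)4, L-(+)-diethyl tartrate, t-BuOOH, 4 Å sieves, −20 °C) gives the (2S,3S)-epoxy alcohol F6.
  - I2/PPh3/imidazole gives the epoxy iodide F7.
  - Zn in EtOH at 70 °C opens it reductively to 18, with the C10–O bond untouched.

**Step 9.**
- Risks: the hindered α-methyl enal may condense slowly with malonic acid, and hot pyridinium carboxylate may strip some silyl ether.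
- Fallback: it sets out from 26 and comes back at 28. TBSCl/imidazole/DMF gives isolated 27. Ph3P=CHCO2Me in CH2Cl2 at 40 °C gives methyl (2E,4E,6S)-8-[(tert-butyldimethylsilyl)oxy]-6-{[(tert-butyldimethylsilyl)oxy]methyl}-4-methylocta-2,4-dienoate F8. LiOH in THF/MeOH/H2O saponifies it to 28.

## Further compounds
F1 | step 8 | (S)-4-vinyldihydrofuran-2(3H)-one | C=C[C@H]1COC(=O)C1
F2 | step 8 | (S)-2-vinylbutane-1,4-diol | C=C[C@@H](CO)CCO
F3 | step 5 | (2R,4S,5R)-5-[(tert-butyldimethylsilyl)oxy]-5-(furan-2-yl)-2,4-dimethylpentan-1-ol | OC[C@H](C)C[C@H](C)[C@@H](O[Si](C)(C)C(C)(C)C)c1ccco1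
F4 | step 5 | tert-butyl{[(1R,2S,4R)-1-(furan-2-yl)-5-iodo-2,4-dimethylpentyl]oxy}dimethylsilane | IC[C@H](C)C[C@H](C)[C@@H](O[Si](C)(C)C(C)(C)C)c1ccco1
F5 | step 5 | (2E,5R,7S,8R)-8-[(tert-butyldimethylsilyl)oxy]-8-(furan-2-yl)-3,5,7-trimethyloct-2-en-1-ol | OC/C=C(\C)C[C@H](C)C[C@H](C)[C@@H](O[Si](C)(C)C(C)(C)C)c1ccco1
F6 | step 5 | {(2S,3S)-3-[(2R,4S,5R)-5-[(tert-butyldimethylsilyl)oxy]-5-(furan-2-yl)-2,4-dimethylpentyl]-3-methyloxiran-2-yl}methanol | OC[C@@H]1O[C@@]1(C)C[C@H](C)C[C@H](C)[C@@H](O[Si](C)(C)C(C)(C)C)c1ccco1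
F7 | step 5 | (2R,3S)-epoxy iodide derived from F6 (CH2OH replaced by CH2I) | IC[C@@H]1O[C@@]1(C)C[C@H](C)C[C@H](C)[C@@H](O[Si](C)(C)C(C)(C)C)c1ccco1
F8 | step 9 | methyl (2E,4E,6S)-8-[(tert-butyldimethylsilyl)oxy]-6-{[(tert-butyldimethylsilyl)oxy]methyl}-4-methylocta-2,4-dienoate | COC(=O)/C=C/C(C)=C/[C@@H](CO[Si](C)(C)C(C)(C)C)CCO[Si](C)(C)C(C)(C)C
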